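**Retrosynthetic overview**

1. The side chain is attached last. The C12–C13 bond is cut (sp3–sp2 Negishi coupling) into decalin iodide 19 and (Z)-iodoalkene ester 25; the geometry and O-differentiation of 25 come from hydroxyl-directed hydroalumination/iodination of but-2-yne-1,4-diol.
2. In 19 the C18 methyl is traced to the C4 enol triflate of ketone 14, and the trans ring fusion (C10–H) to hydrogen-atom-transfer hydrogenation of the Δ1(10) alkene 12.
3. Key disconnection: 12 is opened across C1–C2 and C4–C5 into methylenecyclohexane 9 and acrolein (C2–C3–C4). The two are joined in one Me2AlCl-mediated two-fold ene ([3+3]) annulation that also creates the quaternary C5.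
4. Enabling feature: C10 of ring B lies between the quaternary C9 and the methyl-bearing C5, so the exocyclic C10=C1 alkene of 9 has a single allylic hydrogen (C5–H). C1 and then C5 act in turn as nucleophiles (a C1–C10–C5 1,3-bis-nucleophile) toward the 1,3-bis-electrophile acrolein.
5. Ring order: ring B first (C8 and C9 from asymmetric conjugate methylation/enolate allylation of 2-methylcyclohex-2-en-1-one), ring A in the key step, C10–H last.

Key step: step 6

Remark: atoms are numbered as in clerodanes (ring A = C1–C5 and C10; ring B = C5–C10; side chain C11–C16; methyls C17–C20). Systematic names use their own locants.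

Assumption: the enantiomer of the chiral NHC ligand in step 1 is the one that gives the 3R enolate. The carbinol epimers of 12 and 13 are carried on together, and the configuration at the ring carbon that bears C19 in 5–9 is irrelevant because this carbon becomes sp2 in step 6.

**Route**

Step 1
Reactants: 1 2-methylcyclohex-2-en-1-one
Product: 3 (2S,3R)-2,3-dimethyl-2-(prop-2-en-1-yl)cyclohexan-1-one, via magnesium enolate 2 (not isolated)
Conditions: MeMgBr, Cu(OTf)2 (3 mol %), chiral hydroxyalkyl imidazolinium salt (NHC precursor, 4 mol %), Et2O, −30 °C; then allyl iodide, DMPU, −30 °C to rt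
Reagents that add atoms: methylmagnesium bromide C[Mg]Br; allyl iodide C=CCI
Why: Copper-catalysed asymmetric conjugate addition of the Grignard reagent with trapping of the magnesium enolate: the chiral NHC–copper catalyst should set C8 (3R), and allylation of the tetrasubstituted enolate anti to the new methyl group should set the quaternary C9 (2S, allyl trans to the C8 methyl).

Step 2
Reactants: 3 (2S,3R)-2,3-dimethyl-2-(prop-2-en-1-yl)cyclohexan-1-one
Product: 5 (2S,3R,6R)-2,3,6-trimethyl-2-(prop-2-en-1-yl)cyclohexan-1-one, via lithium enolate 4 (not isolated)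
Conditions: lithium diisopropylamide, THF, −78 °C; MeI, −78 to 0 °C; then NaOMe (cat.), MeOH, rt
Reagents that add atoms: iodomethane CI
Why: Kinetic enolate methylation at the only enolisable position (the future C5) installs C19; the new centre should equilibrate to the equatorial methyl and becomes sp2 in step 6.

Step 3
Reactants: 5 (2S,3R,6R)-2,3,6-trimethyl-2-(prop-2-en-1-yl)cyclohexan-1-one
Product: 7 (2S,3R,6R)-2-(2-hydroxyethyl)-2,3,6-trimethylcyclohexan-1-one, via keto aldehyde 6 (not isolated)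
Conditions: O3, CH2Cl2/MeOH, −78 °C; Me2S; then NaBH4, −78 to −40 °C
Reagents that add atoms: ozone [O-][O+]=O
Why: Ozonolysis of the only C=C bond followed by chemoselective borohydride reduction of the aldehyde; the ketone is shielded by its quaternary and tertiary neighbours.

Step 4
Reactants: 7 (2S,3R,6R)-2-(2-hydroxyethyl)-2,3,6-trimethylcyclohexan-1-one
Product: 8 (2S,3R,6R)-2-{2-[(tert-butyldiphenylsilyl)oxy]ethyl}-2,3,6-trimethylcyclohexan-1-one
Conditions: t-BuPh2SiCl, imidazole, CH2Cl2, rt
Reagents that add atoms: tert-butyl(chloro)diphenylsilane CC(C)(C)[Si](Cl)(c1ccccc1)c1ccccc1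
Why: Standard silylation of the primary alcohol, which masks the hydroxyl group (and any lactol form) before the Lewis-acid step.

Step 5
Reactants: 8 (2S,3R,6R)-2-{2-[(tert-butyldiphenylsilyl)oxy]ethyl}-2,3,6-trimethylcyclohexan-1-one
Product: 9 tert-butyl{2-[(1S,3R,6R)-1,3,6-trimethyl-2-methylidenecyclohexyl]ethoxy}diphenylsilane
Conditions: Ph3PCH3Br, KOtBu, toluene, 90 °C
Reagents that add atoms: methyltriphenylphosphonium bromide (as its ylide) C[P+](c1ccccc1)(c1ccccc1)c1ccccc1.[Br-]
Why: Wittig methylenation under the forcing conditions used for hindered ketones installs C1 as the exocyclic CH2 on C10.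

Step 6
Reactants: 9 tert-butyl{2-[(1S,3R,6R)-1,3,6-trimethyl-2-methylidenecyclohexyl]ethoxy}diphenylsilane; 10 acrolein
Product: 12 (5S,6R,8aR)-5-{2-[(tert-butyldiphenylsilyl)oxy]ethyl}-5,6,8a-trimethyl-1,2,3,5,6,7,8,8a-octahydronaphthalen-1-ol (C1 epimers), via ene adduct aldehyde 11 (not isolated)
Conditions: acrolein (1.5 equiv), Me2AlCl (2.2 equiv), CH2Cl2, −78 to 0 °C
Reagents that add atoms: none
Why: Proposed new method: a Lewis-acid-promoted sequential ene ([3+3]) annulation whose closest known reaction type is the Me2AlCl-mediated two-fold ene annulation of alkylidenecycloalkanes with acrolein or methyl vinyl ketone, applied here to a methylenecyclohexane whose second allylic carbon (C9) is quaternary; the acrolein–Me2AlCl complex should add through its β-carbon (C2) to the unhindered exocyclic CH2 (C1) while the only allylic hydrogen (C5–H) is transferred, which moves the double bond to C5=C10 and leaves aldehyde 11 bound to aluminium. The tetrasubstituted C5=C10 bond should then attack the activated aldehyde carbon C4 through C5 (intramolecular carbonyl-ene reaction of the second type, Prins-like), and the charge that builds up at C10 should be discharged by 1,5-transfer of a C1 hydrogen to the aluminium alkoxide oxygen through a six-membered array, giving the Δ1(10) homoallylic alcohol, with loss of methane from the Al–O–C4 alkoxide making the sequence irreversible. Ring A is the only ring closed, by a six-membered closure that is endo to the C5=C10 bond; it should be preferred over five-membered spiro closure at C10 because C10 is shielded by the quaternary C9 and the chair-like array aligns C4=O with C5. The new quaternary stereocentre C5 is controlled by ring B: in the half-chair with the C8 methyl equatorial the C9 methyl (C20) is pseudoaxial, so C4 should approach C5 from the opposite face and place C19 cis to C20, while the C4 carbinol centre is not controlled and is erased in step 8. The step needs regioselectivity in the first ene reaction (secured because C9 carries no hydrogen), six- over five-membered closure, and the facial selectivity at C5 described above; its liability is the cationic character at C10 (chloride capture or 1,2-methyl shift), which low temperature and the internal proton transfer are expected to suppress.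

Step 7
Reactants: 12 (5S,6R,8aR)-5-{2-[(tert-butyldiphenylsilyl)oxy]ethyl}-5,6,8a-trimethyl-1,2,3,5,6,7,8,8a-octahydronaphthalen-1-ol (C1 epimers)
Product: 13 (4aR,5S,6R,8aR)-5-{2-[(tert-butyldiphenylsilyl)oxy]ethyl}-5,6,8a-trimethyldecahydronaphthalen-1-ol (C1 epimers)
Conditions: Mn(dpm)3 (10 mol %), PhSiH3, t-BuOOH, i-PrOH, rt
Reagents that add atoms: none
Why: Metal-hydride hydrogen-atom-transfer hydrogenation: hydrogen adds to C1, and the tertiary C10 radical should be quenched on the face opposite to the two axial methyl groups at C5 and C9, which gives the trans ring fusion (C10–H anti to C19).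

Step 8
Reactants: 13 (4aR,5S,6R,8aR)-5-{2-[(tert-butyldiphenylsilyl)oxy]ethyl}-5,6,8a-trimethyldecahydronaphthalen-1-ol (C1 epimers)
Product: 14 (4aR,5S,6R,8aR)-5-{2-[(tert-butyldiphenylsilyl)oxy]ethyl}-5,6,8a-trimethyloctahydronaphthalen-1(2H)-one
Conditions: Pr4N[RuO4] (5 mol %), N-methylmorpholine N-oxide, 4 Å MS, CH2Cl2, rt
Reagents that add atoms: none
Why: Perruthenate-catalysed oxidation of the secondary alcohol; both C4 epimers converge on one ketone.

Step 9
Reactants: 14 (4aR,5S,6R,8aR)-5-{2-[(tert-butyldiphenylsilyl)oxy]ethyl}-5,6,8a-trimethyloctahydronaphthalen-1(2H)-one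
Product: 16 (4aR,5S,6R,8aR)-5-{2-[(tert-butyldiphenylsilyl)oxy]ethyl}-5,6,8a-trimethyl-3,4,4a,5,6,7,8,8a-octahydronaphthalen-1-yl trifluoromethanesulfonate, via potassium enolate 15 (not isolated)
Conditions: KN(SiMe3)2, THF, −78 °C; PhNTf2, −78 to 0 °C
Reagents that add atoms: N-phenylbis(trifluoromethanesulfonimide) O=S(=O)(N(c1ccccc1)S(=O)(=O)C(F)(F)F)C(F)(F)F
Why: Enolisation can only occur toward C3 because C5 is quaternary, so O-triflation should give the C3=C4 enol triflate regiospecifically.

Step 10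
Reactants: 16 (4aR,5S,6R,8aR)-5-{2-[(tert-butyldiphenylsilyl)oxy]ethyl}-5,6,8a-trimethyl-3,4,4a,5,6,7,8,8a-octahydronaphthalen-1-yl trifluoromethanesulfonate
Product: 17 tert-butyl{2-[(1S,2R,4aR,8aR)-1,2,4a,5-tetramethyl-1,2,3,4,4a,7,8,8a-octahydronaphthalen-1-yl]ethoxy}diphenylsilane
Conditions: MeMgBr, Fe(acac)3 (5 mol %), THF/NMP, −20 to 0 °C
Reagents that add atoms: methylmagnesium bromide C[Mg]Br
Why: Iron-catalysed cross-coupling of the alkenyl triflate with the methyl Grignard reagent installs C18 and leaves the C3=C4 bond in place.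

Step 11
Reactants: 17 tert-butyl{2-[(1S,2R,4aR,8aR)-1,2,4a,5-tetramethyl-1,2,3,4,4a,7,8,8a-octahydronaphthalen-1-yl]ethoxy}diphenylsilane
Product: 18 2-[(1S,2R,4aR,8aR)-1,2,4a,5-tetramethyl-1,2,3,4,4a,7,8,8a-octahydronaphthalen-1-yl]ethan-1-ol
Conditions: Bu4NF, THF, rt
Reagents that add atoms: none
Why: Fluoride cleavage of the silyl ether frees the C12 alcohol.

Step 12
Reactants: 18 2-[(1S,2R,4aR,8aR)-1,2,4a,5-tetramethyl-1,2,3,4,4a,7,8,8a-octahydronaphthalen-1-yl]ethan-1-ol
Product: 19 (1S,2R,4aR,8aR)-1-(2-iodoethyl)-1,2,4a,5-tetramethyl-1,2,3,4,4a,7,8,8a-octahydronaphthalene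
Conditions: I2, PPh3, imidazole, CH2Cl2, 0 °C to rt
Reagents that add atoms: iodine II
Why: Appel-type iodination of the primary alcohol by SN2 displacement of the oxyphosphonium group.

Step 13
Reactants: 20 but-2-yne-1,4-diol
Product: 21 4-[(tert-butyldimethylsilyl)oxy]but-2-yn-1-ol
Conditions: t-BuMe2SiCl (1 equiv), imidazole, diol (3 equiv), DMF, 0 °C
Reagents that add atoms: tert-butyl(chloro)dimethylsilane CC(C)(C)[Si](C)(C)Cl
Why: Statistical monosilylation with the symmetrical diol in excess.

Step 14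
Reactants: 21 4-[(tert-butyldimethylsilyl)oxy]but-2-yn-1-ol
Product: 23 (2Z)-4-[(tert-butyldimethylsilyl)oxy]-3-iodobut-2-en-1-ol, via cyclic alkenylalanate 22 (not isolated)
Conditions: NaAlH2(OCH2CH2OMe)2, THF, 0 °C; then I2, −78 °C
Reagents that add atoms: iodine II
Why: Hydroxyl-directed trans-hydroalumination places aluminium on the distal alkyne carbon cis to the CH2OH group (five-membered alanate), and iodinolysis with retention should give the (Z)-iodoalkene that fixes the later C13=C14 geometry.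

Step 15
Reactants: 23 (2Z)-4-[(tert-butyldimethylsilyl)oxy]-3-iodobut-2-en-1-ol; 24 icosanoyl chloride
Product: 25 (2Z)-4-[(tert-butyldimethylsilyl)oxy]-3-iodobut-2-en-1-yl icosanoate
Conditions: Et3N, DMAP (cat.), CH2Cl2, 0 °C
Reagents that add atoms: none
Why: Acylation of the free allylic alcohol (the future C15–OH) with the acid chloride while the C16 oxygen stays silylated.

Step 16
Reactants: 19 (1S,2R,4aR,8aR)-1-(2-iodoethyl)-1,2,4a,5-tetramethyl-1,2,3,4,4a,7,8,8a-octahydronaphthalene; 25 (2Z)-4-[(tert-butyldimethylsilyl)oxy]-3-iodobut-2-en-1-yl icosanoate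
Product: 27 (2E)-3-{[(tert-butyldimethylsilyl)oxy]methyl}-5-[(1S,2R,4aR,8aR)-1,2,4a,5-tetramethyl-1,2,3,4,4a,7,8,8a-octahydronaphthalen-1-yl]pent-2-en-1-yl icosanoate, via alkylzinc iodide 26 (not isolated)
Conditions: Zn dust (activated), DMA, 40 °C; then 25, PdCl2(dppf) (5 mol %), THF/DMA, rt to 40 °C
Reagents that add atoms: none
Why: Zinc insertion into the primary iodide followed by Negishi sp3–sp2 coupling with the alkenyl iodide, which proceeds with retention of alkene geometry and tolerates the ester.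

Step 17
Reactants: 27 (2E)-3-{[(tert-butyldimethylsilyl)oxy]methyl}-5-[(1S,2R,4aR,8aR)-1,2,4a,5-tetramethyl-1,2,3,4,4a,7,8,8a-octahydronaphthalen-1-yl]pent-2-en-1-yl icosanoate
Product: 28 (2E)-3-(hydroxymethyl)-5-[(1S,2R,4aR,8aR)-1,2,4a,5-tetramethyl-1,2,3,4,4a,7,8,8a-octahydronaphthalen-1-yl]pent-2-en-1-yl icosanoate (CNP0168335.1)
Conditions: HF·pyridine, pyridine/THF, 0 °C to rt
Reagents that add atoms: none
Why: Buffered fluoride should remove the primary silyl ether without touching the ester, and acyl migration is excluded because C15 and C16 are trans across the double bond.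

**Compound list**

1 | 2-methylcyclohex-2-en-1-one | CC1=CCCCC1=O | starting material
2 | bromomagnesium (3R)-2,3-dimethylcyclohex-1-en-1-olate | C[C@@H]1CCCC(O[Mg]Br)=C1C | intermediate
3 | (2S,3R)-2,3-dimethyl-2-(prop-2-en-1-yl)cyclohexan-1-one | C=CC[C@@]1(C)[C@H](C)CCCC1=O | intermediate
4 | lithium (5R,6S)-5,6-dimethyl-6-(prop-2-en-1-yl)cyclohex-1-en-1-olate | C=CC[C@@]1(C)[C@H](C)CCC=C1O[Li] | intermediate
5 | (2S,3R,6R)-2,3,6-trimethyl-2-(prop-2-en-1-yl)cyclohexan-1-one | C=CC[C@@]1(C)[C@H](C)CC[C@@H](C)C1=O | intermediate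
6 | 2-[(1S,3R,6R)-1,3,6-trimethyl-2-oxocyclohexyl]acetaldehyde | O=CC[C@@]1(C)[C@H](C)CC[C@@H](C)C1=O | intermediate
7 | (2S,3R,6R)-2-(2-hydroxyethyl)-2,3,6-trimethylcyclohexan-1-one | OCC[C@@]1(C)[C@H](C)CC[C@@H](C)C1=O | intermediate
8 | (2S,3R,6R)-2-{2-[(tert-butyldiphenylsilyl)oxy]ethyl}-2,3,6-trimethylcyclohexan-1-one | CC(C)(C)[Si](OCC[C@@]1(C)[C@H](C)CC[C@@H](C)C1=O)(c1ccccc1)c1ccccc1 | intermediate
9 | tert-butyl{2-[(1S,3R,6R)-1,3,6-trimethyl-2-methylidenecyclohexyl]ethoxy}diphenylsilane | CC(C)(C)[Si](OCC[C@@]1(C)[C@H](C)CC[C@@H](C)C1=C)(c1ccccc1)c1ccccc1 | intermediate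
10 | acrolein (prop-2-enal) | C=CC=O | starting material
11 | 4-[(5R,6S)-6-{2-[(tert-butyldiphenylsilyl)oxy]ethyl}-2,5,6-trimethylcyclohex-1-en-1-yl]butanal | CC(C)(C)[Si](OCC[C@@]1(C)[C@H](C)CCC(C)=C1CCCC=O)(c1ccccc1)c1ccccc1 | intermediate
12 | (5S,6R,8aR)-5-{2-[(tert-butyldiphenylsilyl)oxy]ethyl}-5,6,8a-trimethyl-1,2,3,5,6,7,8,8a-octahydronaphthalen-1-ol (C1 epimers) | CC(C)(C)[Si](OCC[C@@]1(C)[C@H](C)CC[C@@]2(C)C(O)CCC=C12)(c1ccccc1)c1ccccc1 | intermediate
13 | (4aR,5S,6R,8aR)-5-{2-[(tert-butyldiphenylsilyl)oxy]ethyl}-5,6,8a-trimethyldecahydronaphthalen-1-ol (C1 epimers) | CC(C)(C)[Si](OCC[C@@]1(C)[C@H](C)CC[C@@]2(C)C(O)CCC[C@H]12)(c1ccccc1)c1ccccc1 | intermediate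
14 | (4aR,5S,6R,8aR)-5-{2-[(tert-butyldiphenylsilyl)oxy]ethyl}-5,6,8a-trimethyloctahydronaphthalen-1(2H)-one | CC(C)(C)[Si](OCC[C@@]1(C)[C@H](C)CC[C@@]2(C)C(=O)CCC[C@H]12)(c1ccccc1)c1ccccc1 | intermediate
15 | potassium (4aR,5S,6R,8aR)-5-{2-[(tert-butyldiphenylsilyl)oxy]ethyl}-5,6,8a-trimethyl-3,4,4a,5,6,7,8,8a-octahydronaphthalen-1-olate | CC(C)(C)[Si](OCC[C@@]1(C)[C@H](C)CC[C@@]2(C)C(O[K])=CCC[C@H]12)(c1ccccc1)c1ccccc1 | intermediate
16 | (4aR,5S,6R,8aR)-5-{2-[(tert-butyldiphenylsilyl)oxy]ethyl}-5,6,8a-trimethyl-3,4,4a,5,6,7,8,8a-octahydronaphthalen-1-yl trifluoromethanesulfonate | CC(C)(C)[Si](OCC[C@@]1(C)[C@H](C)CC[C@@]2(C)C(OS(=O)(=O)C(F)(F)F)=CCC[C@H]12)(c1ccccc1)c1ccccc1 | intermediate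
17 | tert-butyl{2-[(1S,2R,4aR,8aR)-1,2,4a,5-tetramethyl-1,2,3,4,4a,7,8,8a-octahydronaphthalen-1-yl]ethoxy}diphenylsilane | CC(C)(C)[Si](OCC[C@@]1(C)[C@H](C)CC[C@@]2(C)C(C)=CCC[C@H]12)(c1ccccc1)c1ccccc1 | intermediate
18 | 2-[(1S,2R,4aR,8aR)-1,2,4a,5-tetramethyl-1,2,3,4,4a,7,8,8a-octahydronaphthalen-1-yl]ethan-1-ol | OCC[C@@]1(C)[C@H](C)CC[C@@]2(C)C(C)=CCC[C@H]12 | intermediate
19 | (1S,2R,4aR,8aR)-1-(2-iodoethyl)-1,2,4a,5-tetramethyl-1,2,3,4,4a,7,8,8a-octahydronaphthalene | ICC[C@@]1(C)[C@H](C)CC[C@@]2(C)C(C)=CCC[C@H]12 | intermediate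
20 | but-2-yne-1,4-diol | OCC#CCO | starting material
21 | 4-[(tert-butyldimethylsilyl)oxy]but-2-yn-1-ol | CC(C)(C)[Si](C)(C)OCC#CCO | intermediate
22 | sodium 3-{[(tert-butyldimethylsilyl)oxy]methyl}-2,2-bis(2-methoxyethoxy)-2,5-dihydro-1,2-oxaluminol-2-uide (cyclic alkenylalanate) | CC(C)(C)[Si](C)(C)OCC1=CCO[Al-]1(OCCOC)OCCOC.[Na+] | intermediate
23 | (2Z)-4-[(tert-butyldimethylsilyl)oxy]-3-iodobut-2-en-1-ol | OC/C=C(\I)CO[Si](C)(C)C(C)(C)C | intermediate
24 | icosanoyl chloride | CCCCCCCCCCCCCCCCCCCC(=O)Cl | starting material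
25 | (2Z)-4-[(tert-butyldimethylsilyl)oxy]-3-iodobut-2-en-1-yl icosanoate | CCCCCCCCCCCCCCCCCCCC(=O)OC/C=C(\I)CO[Si](C)(C)C(C)(C)C | intermediate
26 | {2-[(1S,2R,4aR,8aR)-1,2,4a,5-tetramethyl-1,2,3,4,4a,7,8,8a-octahydronaphthalen-1-yl]ethyl}zinc iodide | I[Zn]CC[C@@]1(C)[C@H](C)CC[C@@]2(C)C(C)=CCC[C@H]12 | intermediate
27 | (2E)-3-{[(tert-butyldimethylsilyl)oxy]methyl}-5-[(1S,2R,4aR,8aR)-1,2,4a,5-tetramethyl-1,2,3,4,4a,7,8,8a-octahydronaphthalen-1-yl]pent-2-en-1-yl icosanoate | CCCCCCCCCCCCCCCCCCCC(=O)OC/C=C(/CO[Si](C)(C)C(C)(C)C)CC[C@@]1(C)[C@H](C)CC[C@@]2(C)C(C)=CCC[C@H]12 | intermediate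
28 | (2E)-3-(hydroxymethyl)-5-[(1S,2R,4aR,8aR)-1,2,4a,5-tetramethyl-1,2,3,4,4a,7,8,8a-octahydronaphthalen-1-yl]pent-2-en-1-yl icosanoate (CNP0168335.1) | CCCCCCCCCCCCCCCCCCCC(=O)OC/C=C(/CO)CC[C@@]1(C)[C@H](C)CC[C@@]2(C)C(C)=CCC[C@H]12 | target

**Totals and risk**

Total step count: 17. Longest linear sequence: 14 steps (steps 1–12, 16 and 17).

Steps most likely to fail:

1. Step 6 (key step). The second ring closure may be diverted by the cationic character at C10 (chloride transfer from aluminium, or 1,2-methyl migration from C9 or C5). It may also close the five-membered spiro ring at C10 instead of ring A, and the facial selectivity at C5 may be incomplete. The fallback uses known chemistry, sets out from 9 and returns to the route at 14. The intermolecular ene reaction alone (acrolein, 1.0 equiv Me2AlCl, CH2Cl2, −78 °C, early quench) should allow aldehyde 11 to be isolated. Chlorite oxidation (NaClO2, NaH2PO4, 2-methylbut-2-ene, t-BuOH/H2O) would give 4-[(5R,6S)-6-{2-[(tert-butyldiphenylsilyl)oxy]ethyl}-2,5,6-trimethylcyclohex-1-en-1-yl]butanoic acid F1, and (PhSe)2/Bu3P would convert it into the Se-phenyl selenoester F2. With Bu3SnH/AIBN (benzene, 80 °C, slow addition) the acyl radical should close ring A by 6-endo attack on C5 of the tetrasubstituted alkene without any cation. The tertiary C10 radical should then take hydrogen from the stannane on the face away from the two axial methyl groups, which would give ketone 14 directly.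

2. Step 7. Hydrogen-atom transfer to the trisubstituted alkene flanked by two quaternary carbons may be slow, or hydrogen may be delivered to C10 from the wrong face. The fallback sets out from 12 and returns at 13: hydroxyl-directed homogeneous hydrogenation with [Ir(cod)(PCy3)(py)]PF6 (H2, CH2Cl2), in which the homoallylic C4 hydroxyl binds iridium and hydrogen is delivered to C10 from the face that carries C4. No new compound is made (F0).

3. Step 5. The ylide may fail to add to the carbonyl group flanked by a quaternary and a tertiary carbon, with enolisation taking over. The fallback sets out from 8 and returns at 9 by Peterson olefination. Me3SiCH2Li/CeCl3 (THF, −78 °C) should add to the hindered carbonyl to give the β-hydroxysilane (2S,3R,6R)-2-{2-[(tert-butyldiphenylsilyl)oxy]ethyl}-2,3,6-trimethyl-1-[(trimethylsilyl)methyl]cyclohexan-1-ol F3, and KH (THF) would then eliminate trimethylsilanol to give 9.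

Further compounds
F1 | step 6 | 4-[(5R,6S)-6-{2-[(tert-butyldiphenylsilyl)oxy]ethyl}-2,5,6-trimethylcyclohex-1-en-1-yl]butanoic acid | CC(C)(C)[Si](OCC[C@@]1(C)[C@H](C)CCC(C)=C1CCCC(=O)O)(c1ccccc1)c1ccccc1
F2 | step 6 | Se-phenyl 4-[(5R,6S)-6-{2-[(tert-butyldiphenylsilyl)oxy]ethyl}-2,5,6-trimethylcyclohex-1-en-1-yl]butaneselenoate | CC(C)(C)[Si](OCC[C@@]1(C)[C@H](C)CCC(C)=C1CCCC(=O)[Se]c1ccccc1)(c1ccccc1)c1ccccc1
F0 | step 7 | none | none
F3 | step 5 | (2S,3R,6R)-2-{2-[(tert-butyldiphenylsilyl)oxy]ethyl}-2,3,6-trimethyl-1-[(trimethylsilyl)methyl]cyclohexan-1-ol (C1 epimers) | CC(C)(C)[Si](OCC[C@@]1(C)[C@H](C)CC[C@@H](C)C1(O)C[Si](C)(C)C)(c1ccccc1)c1ccccc1
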